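**Strategy.** Everything rests on cutting the C4'–C5' bond in the saturated C1'–C7' heptamethylene tether that links C6 of the 2,4-dihydroxybenzoic acid ring to the (Z)-C8'=C9' alkene. The key step exploits that this tether carries no functionality: C4' is made the terminus of a but-3-enyl arene (lateral allylation of a silyl-protected orsellinate) and C5' the bromide carbon of a (Z)-allylic alcohol derived from (R)-oct-1-yn-3-ol, which supplies the C10' stereocentre. One-pot hydroboration/B-alkyl Suzuki–Miyaura sp3–sp3 coupling then unites the arene with the complete C15 chain in one operation. Acetylation and a single fluoride-mediated global desilylation finish the synthesis.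

Key step: step 6

Remark on the chemistry: the side-chain carbinol centre is R and the alkene Z; commercial (R)-oct-1-yn-3-ol is assumed to be enantiopure, and its carbinol carbon is never involved in bond making or breaking.

**Step 1**
Reactants: 1 orsellinic acid (2,4-dihydroxy-6-methylbenzoic acid)
Product: 2 2-(trimethylsilyl)ethyl 2,4-dihydroxy-6-methylbenzoate
Conditions: 2-(trimethylsilyl)ethanol (1.05 equiv), PPh3, DIAD, THF, 0 °C → rt
Reagents that add atoms: 2-(trimethylsilyl)ethanol, C[Si](C)(C)CCO
Why: Mitsunobu esterification, in which the carboxylic acid (far more acidic than either phenol) is the pronucleophile that displaces the primary alkoxyphosphonium, so the TMSE ester should form chemoselectively.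

**Step 2**
Reactants: 2 2-(trimethylsilyl)ethyl 2,4-dihydroxy-6-methylbenzoate
Product: 3 2-(trimethylsilyl)ethyl 2-methyl-4,6-bis[(triisopropylsilyl)oxy]benzoate
Conditions: TIPSOTf (2.3 equiv), 2,6-lutidine, CH2Cl2, 0 °C → rt
Reagents that add atoms: triisopropylsilyl trifluoromethanesulfonate (TIPSOTf), CC(C)[Si](C(C)C)(C(C)C)OS(=O)(=O)C(F)(F)F
Why: O-silylation with a silyl triflate, reactive enough to silylate also the hydrogen-bonded ortho phenol, giving base-robust aryl TIPS ethers.

**Step 3**
Reactants: 3 2-(trimethylsilyl)ethyl 2-methyl-4,6-bis[(triisopropylsilyl)oxy]benzoate; 4 allyl bromide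
Product: 6 2-(trimethylsilyl)ethyl 2-(but-3-en-1-yl)-4,6-bis[(triisopropylsilyl)oxy]benzoate, via benzylic organolithium 5 (not isolated)
Conditions: LDA (1.3 equiv), THF, −78 °C; then 4, −78 → −20 °C; aq. NH4Cl
Reagents that add atoms: none
Why: Lateral (benzylic) lithiation of an ortho-toluate, in which LDA removes a proton of the ring methyl group activated vinylogously by the ester and the resulting anion is C-alkylated by allyl bromide (SN2).

**Step 4**
Reactants: 7 (R)-oct-1-yn-3-ol; 8 1,3-dibromopropane
Product: 10 (6R)-1-bromoundec-4-yn-6-ol, via dilithiated alkynol 9 (not isolated)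
Conditions: n-BuLi (2.05 equiv), THF, −78 → 0 °C; DMPU, then added to 8 (4 equiv), −78 °C → rt; H2O
Reagents that add atoms: none
Why: Alkylation of a propargylic alcohol dianion, in which the C-lithio acetylide is far more nucleophilic than the lithium alkoxide and displaces one bromide of the excess dihalide, leaving the carbinol centre untouched.

**Step 5**
Reactants: 10 (6R)-1-bromoundec-4-yn-6-ol
Product: 11 (4Z,6R)-1-bromoundec-4-en-6-ol
Conditions: H2 (1 atm), Lindlar catalyst (Pd/CaCO3, Pb-poisoned), quinoline, EtOAc, rt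
Reagents that add atoms: none
Why: Lindlar semihydrogenation, in which syn delivery of H2 on the poisoned palladium surface should give the Z-alkene without over-reduction or C–Br hydrogenolysis.

**Step 6**
Reactants: 6 2-(trimethylsilyl)ethyl 2-(but-3-en-1-yl)-4,6-bis[(triisopropylsilyl)oxy]benzoate; 11 (4Z,6R)-1-bromoundec-4-en-6-ol
Product: 13 2-(trimethylsilyl)ethyl 2-[(8Z,10R)-10-hydroxypentadec-8-en-1-yl]-4,6-bis[(triisopropylsilyl)oxy]benzoate, via B-alkyl-9-BBN borane 12 (not isolated)
Conditions: 6 (1.3 equiv), 9-BBN (1.25 equiv), THF, 0 °C → rt; then 11, Pd(OAc)2 (4 mol %), PCy3 (8 mol %), K3PO4·H2O, THF, rt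
Reagents that add atoms: none
Why: 9-BBN adds anti-Markovnikov to the only alkene of 6, placing boron on the terminal carbon; Pd(0)(PCy3)2 then inserts into the primary C–Br bond of 11 by an SN2-type oxidative addition, the hydroxide-activated borate transfers its primary alkyl group to palladium, and reductive elimination forges the CH2–CH2 bond. The closest known reaction type is the B-alkyl Suzuki–Miyaura coupling of unactivated primary alkyl bromides bearing β-hydrogens with alkyl-9-BBN reagents under Pd/trialkylphosphine catalysis at room temperature. No ring is closed and no stereocentre is created; the carbinol centre and the Z-alkene of 11 are spectators and should be retained. The step needs regioselective hydroboration (secured by the bulk of 9-BBN on a monosubstituted alkene), exclusive transfer of the primary alkyl group from boron rather than the bicyclic secondary B–C bonds, and coupling faster than β-hydride elimination (secured by the bulky, electron-rich PCy3). Complete hydroboration of 6 before 11 is added keeps B–H away from the Z-alkene, and the mild phosphate base should spare the TMSE ester, the aryl TIPS ethers and the free allylic alcohol.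

**Step 7**
Reactants: 13 2-(trimethylsilyl)ethyl 2-[(8Z,10R)-10-hydroxypentadec-8-en-1-yl]-4,6-bis[(triisopropylsilyl)oxy]benzoate
Product: 14 2-(trimethylsilyl)ethyl 2-[(8Z,10R)-10-(acetyloxy)pentadec-8-en-1-yl]-4,6-bis[(triisopropylsilyl)oxy]benzoate
Conditions: Ac2O, pyridine, DMAP (cat.), CH2Cl2, 0 °C → rt
Reagents that add atoms: acetic anhydride, CC(=O)OC(C)=O
Why: DMAP-catalysed O-acylation of the only free hydroxyl group, which proceeds at oxygen and therefore retains the R configuration.

**Step 8**
Reactants: 14 2-(trimethylsilyl)ethyl 2-[(8Z,10R)-10-(acetyloxy)pentadec-8-en-1-yl]-4,6-bis[(triisopropylsilyl)oxy]benzoate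
Product: 15 2-[(8Z,10R)-10-(acetyloxy)pentadec-8-en-1-yl]-4,6-dihydroxybenzoic acid
Conditions: TBAF (4 equiv), THF, 0 °C → rt; cold dilute HCl to pH 3
Reagents that add atoms: none
Why: Fluoride-mediated global desilylation, in which fluoride cleaves both aryl O–Si bonds and attacks the Me3Si group of the TMSE ester, which fragments to ethene and the carboxylate, while the secondary acetate and the Z-alkene should be inert at this temperature.

**Compound list**
1 | orsellinic acid (2,4-dihydroxy-6-methylbenzoic acid) | Cc1cc(O)cc(O)c1C(=O)O | starting material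
2 | 2-(trimethylsilyl)ethyl 2,4-dihydroxy-6-methylbenzoate | Cc1cc(O)cc(O)c1C(=O)OCC[Si](C)(C)C | intermediate
3 | 2-(trimethylsilyl)ethyl 2-methyl-4,6-bis[(triisopropylsilyl)oxy]benzoate | Cc1cc(O[Si](C(C)C)(C(C)C)C(C)C)cc(O[Si](C(C)C)(C(C)C)C(C)C)c1C(=O)OCC[Si](C)(C)C | intermediate
4 | allyl bromide (3-bromoprop-1-ene) | C=CCBr | starting material
5 | 2-(trimethylsilyl)ethyl 2-(lithiomethyl)-4,6-bis[(triisopropylsilyl)oxy]benzoate | [Li]Cc1cc(O[Si](C(C)C)(C(C)C)C(C)C)cc(O[Si](C(C)C)(C(C)C)C(C)C)c1C(=O)OCC[Si](C)(C)C | intermediate (not isolated)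
6 | 2-(trimethylsilyl)ethyl 2-(but-3-en-1-yl)-4,6-bis[(triisopropylsilyl)oxy]benzoate | C=CCCc1cc(O[Si](C(C)C)(C(C)C)C(C)C)cc(O[Si](C(C)C)(C(C)C)C(C)C)c1C(=O)OCC[Si](C)(C)C | intermediate
7 | (R)-oct-1-yn-3-ol | CCCCC[C@H](C#C)O | starting material
8 | 1,3-dibromopropane | BrCCCBr | starting material
9 | lithium (3R)-1-lithiooct-1-yn-3-olate | CCCCC[C@H](C#C[Li])O[Li] | intermediate (not isolated)
10 | (6R)-1-bromoundec-4-yn-6-ol | CCCCC[C@H](C#CCCCBr)O | intermediate
11 | (4Z,6R)-1-bromoundec-4-en-6-ol | CCCCC[C@H](/C=C\CCCBr)O | intermediate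
12 | 2-(trimethylsilyl)ethyl 2-[4-(9-borabicyclo[3.3.1]nonan-9-yl)butyl]-4,6-bis[(triisopropylsilyl)oxy]benzoate | C(CCCc1cc(O[Si](C(C)C)(C(C)C)C(C)C)cc(O[Si](C(C)C)(C(C)C)C(C)C)c1C(=O)OCC[Si](C)(C)C)B1C2CCCC1CCC2 | intermediate (not isolated)
13 | 2-(trimethylsilyl)ethyl 2-[(8Z,10R)-10-hydroxypentadec-8-en-1-yl]-4,6-bis[(triisopropylsilyl)oxy]benzoate | CCCCC[C@H](/C=C\CCCCCCCc1cc(O[Si](C(C)C)(C(C)C)C(C)C)cc(O[Si](C(C)C)(C(C)C)C(C)C)c1C(=O)OCC[Si](C)(C)C)O | intermediate
14 | 2-(trimethylsilyl)ethyl 2-[(8Z,10R)-10-(acetyloxy)pentadec-8-en-1-yl]-4,6-bis[(triisopropylsilyl)oxy]benzoate | CCCCC[C@H](/C=C\CCCCCCCc1cc(O[Si](C(C)C)(C(C)C)C(C)C)cc(O[Si](C(C)C)(C(C)C)C(C)C)c1C(=O)OCC[Si](C)(C)C)OC(C)=O | intermediate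
15 | 2-[(8Z,10R)-10-(acetyloxy)pentadec-8-en-1-yl]-4,6-dihydroxybenzoic acid | CCCCC[C@H](/C=C\CCCCCCCc1cc(O)cc(O)c1C(=O)O)OC(C)=O | target

**Total step count:** 8
**Longest linear sequence:** 6 steps (1 → 2 → 3 → 6 → 13 → 14 → 15; steps 1, 2, 3, 6, 7, 8)

**Steps most likely to fail**

Step 6. The alkyl–palladium intermediate may undergo β-hydride elimination or reduction faster than transmetalation, and palladium hydride formed in this way may isomerise the Z-alkene; partial loss of an aryl silyl ether to the phosphate base is a further possibility. The fallback sets out from 3 and 11 and comes back at 13; it makes the same CH2–CH2 bond with reversed polarity by a copper-catalysed Grignard/alkyl bromide coupling. Compound 3 is relithiated (LDA, THF, −78 °C) to 5, which is added to excess 1,3-dibromopropane 8 to give 2-(trimethylsilyl)ethyl 2-(4-bromobutyl)-4,6-bis[(triisopropylsilyl)oxy]benzoate F1. Alcohol 11 is silylated (TESCl, imidazole, CH2Cl2) to {[(4Z,6R)-1-bromoundec-4-en-6-yl]oxy}triethylsilane F2, and magnesium in THF converts this into [(4Z,6R)-6-(triethylsilyloxy)undec-4-en-1-yl]magnesium bromide F3. Coupling of F3 with F1 (Li2CuCl4 cat., NMP, THF, 0 °C; the di-ortho-substituted ester should resist the Grignard reagent under these conditions) should give 2-(trimethylsilyl)ethyl 2-[(8Z,10R)-10-(triethylsilyloxy)pentadec-8-en-1-yl]-4,6-bis[(triisopropylsilyl)oxy]benzoate F4. PPTS in MeOH/CH2Cl2 then removes the alkyl TES ether in preference to the more acid-stable aryl TIPS ethers and returns 13.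

Step 3. The benzylic anion of the bulky bis-silyl ether may form sluggishly or attack the ester of a second molecule, and double allylation or silyl migration could compete. The fallback sets out from 2 and comes back at 6; the benzylic C–C bond is made on the chelating bis(methoxymethyl) ether, the substrate class on which lateral toluate lithiation is best established, and the silyl ethers are installed only afterwards. Compound 2 is treated with NaH and MOMCl in DMF to give 2-(trimethylsilyl)ethyl 2,4-bis(methoxymethoxy)-6-methylbenzoate F5. LDA in THF at −78 °C converts it into 2-(trimethylsilyl)ethyl 2-(lithiomethyl)-4,6-bis(methoxymethoxy)benzoate F6, which is alkylated with allyl bromide 4 to 2-(trimethylsilyl)ethyl 2-(but-3-en-1-yl)-4,6-bis(methoxymethoxy)benzoate F7. Dilute HCl in MeOH at 40 °C removes both MOM groups to give 2-(trimethylsilyl)ethyl 2-(but-3-en-1-yl)-4,6-dihydroxybenzoate F8, and TIPSOTf/2,6-lutidine in CH2Cl2 then delivers 6.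

Step 8. Basic fluoride may cleave the secondary acetate while the TMSE ester is being removed, and the resorcylic acid may decarboxylate on a too acidic or warm work-up. The fallback sets out from 13 and comes back at 15; the acetate is introduced only after the fluoride step, and the selectivity comes from the much higher lability of aryl acetates. Compound 13 is treated with TBAF in THF (then cold dilute HCl) to give 2-[(8Z,10R)-10-hydroxypentadec-8-en-1-yl]-4,6-dihydroxybenzoic acid F9. Peracetylation (Ac2O, pyridine, DMAP cat.; aqueous work-up hydrolyses the mixed anhydride) should give 2,4-bis(acetyloxy)-6-[(8Z,10R)-10-(acetyloxy)pentadec-8-en-1-yl]benzoic acid F10. Mild methanolysis (NH4OAc, MeOH–H2O, rt) then cleaves the two phenolic acetates, leaves the secondary alkyl acetate and gives 15.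

**Further compounds**
F1 | step 6 | 2-(trimethylsilyl)ethyl 2-(4-bromobutyl)-4,6-bis[(triisopropylsilyl)oxy]benzoate | BrCCCCc1cc(O[Si](C(C)C)(C(C)C)C(C)C)cc(O[Si](C(C)C)(C(C)C)C(C)C)c1C(=O)OCC[Si](C)(C)C
F2 | step 6 | {[(4Z,6R)-1-bromoundec-4-en-6-yl]oxy}triethylsilane | CCCCC[C@H](/C=C\CCCBr)O[Si](CC)(CC)CC
F3 | step 6 | [(4Z,6R)-6-(triethylsilyloxy)undec-4-en-1-yl]magnesium bromide | CCCCC[C@H](/C=C\CCC[Mg]Br)O[Si](CC)(CC)CC
F4 | step 6 | 2-(trimethylsilyl)ethyl 2-[(8Z,10R)-10-(triethylsilyloxy)pentadec-8-en-1-yl]-4,6-bis[(triisopropylsilyl)oxy]benzoate | CCCCC[C@H](/C=C\CCCCCCCc1cc(O[Si](C(C)C)(C(C)C)C(C)C)cc(O[Si](C(C)C)(C(C)C)C(C)C)c1C(=O)OCC[Si](C)(C)C)O[Si](CC)(CC)CC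
F5 | step 3 | 2-(trimethylsilyl)ethyl 2,4-bis(methoxymethoxy)-6-methylbenzoate | Cc1cc(OCOC)cc(OCOC)c1C(=O)OCC[Si](C)(C)C
F6 | step 3 | 2-(trimethylsilyl)ethyl 2-(lithiomethyl)-4,6-bis(methoxymethoxy)benzoate | [Li]Cc1cc(OCOC)cc(OCOC)c1C(=O)OCC[Si](C)(C)C
F7 | step 3 | 2-(trimethylsilyl)ethyl 2-(but-3-en-1-yl)-4,6-bis(methoxymethoxy)benzoate | C=CCCc1cc(OCOC)cc(OCOC)c1C(=O)OCC[Si](C)(C)C
F8 | step 3 | 2-(trimethylsilyl)ethyl 2-(but-3-en-1-yl)-4,6-dihydroxybenzoate | C=CCCc1cc(O)cc(O)c1C(=O)OCC[Si](C)(C)C
F9 | step 8 | 2-[(8Z,10R)-10-hydroxypentadec-8-en-1-yl]-4,6-dihydroxybenzoic acid | CCCCC[C@H](/C=C\CCCCCCCc1cc(O)cc(O)c1C(=O)O)O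
F10 | step 8 | 2,4-bis(acetyloxy)-6-[(8Z,10R)-10-(acetyloxy)pentadec-8-en-1-yl]benzoic acid | CCCCC[C@H](/C=C\CCCCCCCc1cc(OC(C)=O)cc(OC(C)=O)c1C(=O)O)OC(C)=O
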